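C7–C8, C4a–C5 [3+3] route to CNP0257825.1 on a kojic acid pyranone

Retrosynthetic cuts, in order: the three benzyl–oxygen bonds; the C2–H and C3–H bonds, leading back to a flat 3-methoxyflavone; C7–C8 and C4a–C5 of ring A; and the C2–C1' bond to ring B.
Enabling feature: C8, C8a, C4a, C4, C3, C2, O1 and the oxygen on C3 form the skeleton of a 6-methyl-3-methoxy-4-pyranone, with C8 as its acidic methyl group and C4a as its free ring CH. C5, C6, C7 and their three oxygens form a methoxymalonate unit.
This unit is used as the ketene O,S-acetal ester MeO2C–C(OMe)=C(OMe)SMe. It has no acidic hydrogen and is reached by S-methylation, whereas an all-oxygen acetal would need O-methylation of a malonate enolate, which goes to carbon. It loses thiolate, so OMe stays on C7.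
Forward order: ring C comes ready-made from kojic acid, ring B (from methoxyhydroquinone) is joined by Suzuki coupling, ring A is closed by the [3+3] annulation, and reduction and deprotection follow.
Stereochemistry: C2 is set by a ligand-controlled copper hydride 1,4-reduction of C2=C3. C3 follows by acid equilibration to the diequatorial 2,3-trans ketone, and the neutral final hydrogenolysis touches neither centre.

Key step: step 11

Assumption: one enantiomer of DTBM-SEGPHOS is taken to expose the face of C2 that leads to 2R. Whichever one does so is used.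

Step 1
Reactants: 1 kojic acid
Product: 2 chlorokojic acid [2-(chloromethyl)-5-hydroxy-4H-pyran-4-one]
Conditions: SOCl2 (neat), rt
Reagents that add atoms: thionyl chloride, ClS(Cl)=O
Why: Chlorodehydroxylation through the chlorosulfite converts only the primary allylic-type alcohol and leaves the enolic 5-hydroxyl alone, as in the standard preparation of this compound.

Step 2
Reactants: 2 chlorokojic acid
Product: 3 allomaltol [5-hydroxy-2-methyl-4H-pyran-4-one]
Conditions: Zn dust, conc. HCl, H2O, 70 °C
Reagents that add atoms: none
Why: Zinc/acid reductive dehalogenation of the activated chloride is routine, and it is placed before the ring bromination because zinc would also strip a ring bromide.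

Step 3
Reactants: 3 allomaltol
Product: 4 2-bromo-3-hydroxy-6-methyl-4H-pyran-4-one
Conditions: NBS, MeCN, 0 °C to rt, dark
Reagents that add atoms: N-bromosuccinimide, O=C1CCC(=O)N1Br
Why: Electrophilic bromination goes to the ring carbon ortho to the enolic hydroxyl and next to the ring oxygen, the site at which kojic acid derivatives also undergo Mannich and aldol reactions.

Step 4
Reactants: 4 2-bromo-3-hydroxy-6-methyl-4H-pyran-4-one
Product: 5 2-bromo-3-methoxy-6-methyl-4H-pyran-4-one
Conditions: MeI, K2CO3, acetone, reflux
Reagents that add atoms: iodomethane, CI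
Why: Williamson methylation of the acidic enolic hydroxyl installs the future C3 methoxy group and removes the only acidic proton before the coupling.

Step 5
Reactants: 6 methoxyhydroquinone
Product: 7 1,4-bis(benzyloxy)-2-methoxybenzene
Conditions: BnBr (2.2 equiv), K2CO3, DMF, 60 °C, N2
Reagents that add atoms: benzyl bromide, BrCc1ccccc1
Why: Double Williamson etherification masks the oxidation-prone hydroquinone with groups that tolerate amide bases and silanes and leave together in the last step.

Step 6
Reactants: 7 1,4-bis(benzyloxy)-2-methoxybenzene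
Product: 8 1,4-bis(benzyloxy)-2-bromo-5-methoxybenzene
Conditions: NBS, MeCN, 0 °C
Reagents that add atoms: N-bromosuccinimide, O=C1CCC(=O)N1Br
Why: Electrophilic aromatic bromination of a 1,2,4-trialkoxybenzene goes to the one position that is para to the methoxy group and ortho to a benzyloxy group, which is the future C1'.

Step 7
Reactants: 8 1,4-bis(benzyloxy)-2-bromo-5-methoxybenzene
Product: 10 2-[2,5-bis(benzyloxy)-4-methoxyphenyl]-4,4,5,5-tetramethyl-1,3,2-dioxaborolane, via aryllithium 9 (not isolated)
Conditions: n-BuLi, THF, −78 °C; iPrOBpin, −78 °C to rt; 1 M HCl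
Reagents that add atoms: 2-isopropoxy-4,4,5,5-tetramethyl-1,3,2-dioxaborolane, CC(C)OB1OC(C)(C)C(C)(C)O1
Why: Bromine–lithium exchange outruns any benzylic deprotonation at −78 °C, and borylation gives the pinacol ester, which resists protodeboronation better than the free electron-rich boronic acid.

Step 8
Reactants: 5 2-bromo-3-methoxy-6-methyl-4H-pyran-4-one; 10 ring B pinacol boronate
Product: 11 2-[2,5-bis(benzyloxy)-4-methoxyphenyl]-3-methoxy-6-methyl-4H-pyran-4-one
Conditions: Pd(OAc)2 (3 mol %), SPhos (6 mol %), K3PO4, toluene–H2O, 80 °C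
Reagents that add atoms: none
Why: In this Suzuki–Miyaura coupling the C–Br bond of the vinylogous acyl bromide adds readily to zerovalent palladium, the biaryl phosphine copes with the two ortho substituents, and the mild phosphate base spares the pyranone ring.

Step 9
Reactants: 12 carbon disulfide
Product: 14 O,S-dimethyl dithiocarbonate, via sodium O-methyl xanthate 13 (not isolated)
Conditions: NaOMe, MeOH, 0 °C; MeI, rt
Reagents that add atoms: sodium methoxide, [Na+].[O-]C; iodomethane, CI
Why: Xanthate formation and S-methylation, the first half of the Chugaev sequence, give a non-enolisable thioacyl donor that carries the future C7 methoxy group.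

Step 10
Reactants: 15 methyl methoxyacetate; 14 O,S-dimethyl dithiocarbonate
Product: 17 methyl 2,3-dimethoxy-3-(methylsulfanyl)prop-2-enoate (E/Z mixture), via lithium enethiolate 16 (not isolated)
Conditions: LiN(SiMe3)2 (2.2 equiv) added to 15 + 14, THF, −78 °C; MeI (2.5 equiv), −78 °C to rt
Reagents that add atoms: iodomethane, CI
Why: In this crossed Claisen-type thioacylation the ester enolate adds to the thiocarbonyl carbon and methanethiolate leaves, the second equivalent of base drains the acidic β-thioxo ester into 16, and the soft sulfur is methylated selectively, as in the usual preparation of push–pull ketene S-acetals.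

Step 11
Reactants: 11 2-aryl-3-methoxy-6-methyl-4-pyranone; 17 ketene O,S-acetal ester
Product: 19 2-[2,5-bis(benzyloxy)-4-methoxyphenyl]-5-hydroxy-3,6,7-trimethoxy-4H-chromen-4-one, via open-chain butenoate 18 (not isolated)
Conditions: LiN(SiMe3)2 (3.3 equiv), THF, −78 °C; 17 (1.2 equiv), −78 °C to rt, then 50 °C; 1 M HCl
Reagents that add atoms: none
Why: Proposed new method: the 6-methyl group of 11 is the γ-position of a cross-conjugated vinylogous ester and is lithiated by the amide base, the soft dienolate attacks through its CH2 terminus at the O,S-acetal carbon of 17, and the resulting ester enolate expels methanethiolate, the better nucleofuge, so that C7–C8 forms and OMe stays on C7 (18). The surplus base, present from the start so that 18 cannot quench unreacted dienolate, deprotonates the doubly activated C8 methylene, and the extended enolate attacks the ester carbonyl through the pyranone CH carbon to form C4a–C5 in a 6-(enolexo)-exo-trig Dieckmann-type closure (equally a 6π closure of the oxido-triene), after which loss of methoxide and of the C4a proton gives the ring A phenolate. The closest known reactions are the vinylogous Claisen acylation of 2-methyl-4-pyranone anions and the base-induced [3+3] benzannulation of carbanions with α-oxo ketene dithioacetals. The step needs attack at the acetal carbon before the ester carbon, since the reverse order would give the 7-hydroxy-5,6-dimethoxy isomer, and this is secured by the push–pull deactivation of the ester carbonyl, the softness of the delocalised anion and the thiolate leaving group. Intramolecular O-acylation does not compete because the C4 oxygen could reach the ester only through an eight-membered ring, and the geometry on C6=C7 is no obstacle because that bond loses its double-bond character in the anion. No stereocentre is formed, and aromatisation to a chelated lithium phenolate should make the sequence irreversible.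

Step 12
Reactants: 19 5-hydroxyflavone
Product: 20 5-(benzyloxy)-2-[2,5-bis(benzyloxy)-4-methoxyphenyl]-3,6,7-trimethoxy-4H-chromen-4-one
Conditions: BnBr, K2CO3, DMF, 70 °C
Reagents that add atoms: benzyl bromide, BrCc1ccccc1
Why: Williamson etherification under warm carbonate/DMF conditions is routine for chelated 5-hydroxyflavones, removes the proton that would destroy copper hydride and silane, and adds a group that leaves with the others.

Step 13
Reactants: 20 tri-O-benzyl flavone
Product: 23 (2R,3R)-5-(benzyloxy)-2-[2,5-bis(benzyloxy)-4-methoxyphenyl]-3,6,7-trimethoxychroman-4-one, via silyl enol ether 21 (not isolated), via cis ketone 22 (not isolated)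
Conditions: Cu(OAc)2 (5 mol %), DTBM-SEGPHOS (5.5 mol %, the enantiomer that delivers 2R), (EtO)2MeSiH (3 equiv), toluene, rt; then 1 M HCl, THF–MeOH, 40 °C
Reagents that add atoms: none
Why: Proposed new method: the ligated monovalent copper hydride formed from Cu(OAc)2 and the silane should deliver hydride to C2 on the face left open by the C2-symmetric bisphosphine (this sets 2R), σ-bond metathesis with the silane traps the copper enolate as 21 before β-aryloxide loss can open ring C, and aqueous acid then protonates C3, first mainly anti to the aryl group (22), and equilibrates it through the neutral enol to the diequatorial trans ketone without forming the free enolate that would racemise C2 by retro-oxa-Michael opening; the closest known reaction is the asymmetric copper hydride 1,4-hydrosilylation of 2-substituted chromones and β,β-disubstituted enones, which has not been shown on the tetrasubstituted double bond of a 3-alkoxyflavone.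

Step 14
Reactants: 23 (2R,3R)-tri-O-benzyl flavanonol methyl ether
Product: 24 (2R,3R)-2-(2,5-dihydroxy-4-methoxyphenyl)-5-hydroxy-3,6,7-trimethoxychroman-4-one (CNP0257825.1)
Conditions: H2 (1 atm), 10% Pd/C, EtOAc–THF, rt; work-up under argon
Reagents that add atoms: none
Why: Catalytic hydrogenolysis removes the three aryl benzyl ethers under neutral conditions, which neither enolise C3 nor open ring C, and it is stopped at the calculated uptake so that the C2–O1 bond and the chelated ketone stay intact.

Compound list
1 | kojic acid, 5-hydroxy-2-(hydroxymethyl)-4H-pyran-4-one | OCc1cc(=O)c(O)co1 | starting material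
2 | chlorokojic acid, 2-(chloromethyl)-5-hydroxy-4H-pyran-4-one | ClCc1cc(=O)c(O)co1 | intermediate
3 | allomaltol, 5-hydroxy-2-methyl-4H-pyran-4-one | Cc1cc(=O)c(O)co1 | intermediate
4 | 2-bromo-3-hydroxy-6-methyl-4H-pyran-4-one | Cc1cc(=O)c(O)c(Br)o1 | intermediate
5 | 2-bromo-3-methoxy-6-methyl-4H-pyran-4-one | Cc1cc(=O)c(OC)c(Br)o1 | intermediate
6 | methoxyhydroquinone, 2-methoxybenzene-1,4-diol | COc1cc(O)ccc1O | starting material
7 | 1,4-bis(benzyloxy)-2-methoxybenzene | COc1cc(OCc2ccccc2)ccc1OCc1ccccc1 | intermediate
8 | 1,4-bis(benzyloxy)-2-bromo-5-methoxybenzene | COc1cc(OCc2ccccc2)c(Br)cc1OCc1ccccc1 | intermediate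
9 | [2,5-bis(benzyloxy)-4-methoxyphenyl]lithium | COc1cc(OCc2ccccc2)c([Li])cc1OCc1ccccc1 | intermediate
10 | 2-[2,5-bis(benzyloxy)-4-methoxyphenyl]-4,4,5,5-tetramethyl-1,3,2-dioxaborolane | COc1cc(OCc2ccccc2)c(B2OC(C)(C)C(C)(C)O2)cc1OCc1ccccc1 | intermediate
11 | 2-[2,5-bis(benzyloxy)-4-methoxyphenyl]-3-methoxy-6-methyl-4H-pyran-4-one | Cc1cc(=O)c(OC)c(-c2cc(OCc3ccccc3)c(OC)cc2OCc2ccccc2)o1 | intermediate
12 | carbon disulfide | S=C=S | starting material
13 | sodium O-methyl dithiocarbonate (xanthate) | [Na+].[S-]C(=S)OC | intermediate
14 | O,S-dimethyl dithiocarbonate | COC(=S)SC | intermediate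
15 | methyl methoxyacetate | COCC(=O)OC | starting material
16 | lithium 1,2,3-trimethoxy-3-oxoprop-1-ene-1-thiolate | [Li+].[S-]C(OC)=C(OC)C(=O)OC | intermediate
17 | methyl 2,3-dimethoxy-3-(methylsulfanyl)prop-2-enoate, E/Z mixture | COC(=O)C(OC)=C(OC)SC | intermediate
18 | methyl 4-{6-[2,5-bis(benzyloxy)-4-methoxyphenyl]-5-methoxy-4-oxo-4H-pyran-2-yl}-2,3-dimethoxybut-2-enoate | COC(=O)C(OC)=C(OC)Cc1cc(=O)c(OC)c(-c2cc(OCc3ccccc3)c(OC)cc2OCc2ccccc2)o1 | intermediate
19 | 2-[2,5-bis(benzyloxy)-4-methoxyphenyl]-5-hydroxy-3,6,7-trimethoxy-4H-chromen-4-one | COc1cc(OCc2ccccc2)c(-c2oc3cc(OC)c(OC)c(O)c3c(=O)c2OC)cc1OCc1ccccc1 | intermediate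
20 | 5-(benzyloxy)-2-[2,5-bis(benzyloxy)-4-methoxyphenyl]-3,6,7-trimethoxy-4H-chromen-4-one | COc1cc(OCc2ccccc2)c(-c2oc3cc(OC)c(OC)c(OCc4ccccc4)c3c(=O)c2OC)cc1OCc1ccccc1 | intermediate
21 | (2R)-5-(benzyloxy)-2-[2,5-bis(benzyloxy)-4-methoxyphenyl]-4-{[diethoxy(methyl)silyl]oxy}-3,6,7-trimethoxy-2H-chromene | COc1cc(OCc2ccccc2)c([C@H]2Oc3cc(OC)c(OC)c(OCc4ccccc4)c3C(O[Si](C)(OCC)OCC)=C2OC)cc1OCc1ccccc1 | intermediate
22 | (2R,3S)-5-(benzyloxy)-2-[2,5-bis(benzyloxy)-4-methoxyphenyl]-3,6,7-trimethoxychroman-4-one, 2,3-cis | COc1cc(OCc2ccccc2)c([C@H]2Oc3cc(OC)c(OC)c(OCc4ccccc4)c3C(=O)[C@H]2OC)cc1OCc1ccccc1 | intermediate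
23 | (2R,3R)-5-(benzyloxy)-2-[2,5-bis(benzyloxy)-4-methoxyphenyl]-3,6,7-trimethoxychroman-4-one, 2,3-trans | COc1cc(OCc2ccccc2)c([C@H]2Oc3cc(OC)c(OC)c(OCc4ccccc4)c3C(=O)[C@@H]2OC)cc1OCc1ccccc1 | intermediate
24 | (2R,3R)-2-(2,5-dihydroxy-4-methoxyphenyl)-5-hydroxy-3,6,7-trimethoxychroman-4-one, CNP0257825.1 | COc1cc(O)c([C@H]2Oc3cc(OC)c(OC)c(O)c3C(=O)[C@@H]2OC)cc1O | target

Total step count: 14. Longest linear sequence: 9 steps (1, 2, 3, 4, 8, 11, 12, 13, 14).

Steps most likely to fail

Step 11. The dienolate may attack the ester carbonyl before the acetal carbon. The sequence may stall at the open-chain stage, because the ester belongs to the same delocalised anion that must attack it. Thiolate or methoxide may also open the pyranone ring.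
The fallback uses known chemistry in which ring A is bought and ring C is closed instead. It sets out from 8 and rejoins the route at 20.
- Aryllithium 9, made from 8 as in step 7, is quenched with CO2 to give 2,5-bis(benzyloxy)-4-methoxybenzoic acid F1.
- Oxalyl chloride with catalytic DMF turns this into 2,5-bis(benzyloxy)-4-methoxybenzoyl chloride F2.
- Commercial 3,4,5-trimethoxyphenol is C-acylated ortho to its hydroxyl with methoxyacetic acid in BF3·OEt2 at 80 °C (Friedel–Crafts acylation), giving 1-(6-hydroxy-2,3,4-trimethoxyphenyl)-2-methoxyethan-1-one F3.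
- F3 is treated with LiN(SiMe3)2 (3 equiv) in THF at −78 °C and then with F2. This C-acylates the ketone enolate, in the direct form of the Baker–Venkataraman synthesis, to 1-[2,5-bis(benzyloxy)-4-methoxyphenyl]-3-(6-hydroxy-2,3,4-trimethoxyphenyl)-2-methoxypropane-1,3-dione F4.
- p-TsOH in warm toluene cyclodehydrates F4 to 2-[2,5-bis(benzyloxy)-4-methoxyphenyl]-3,5,6,7-tetramethoxy-4H-chromen-4-one F5.
- BCl3 in CH2Cl2 at low temperature removes the chelated 5-O-methyl group together with both benzyl groups, giving 2-(2,5-dihydroxy-4-methoxyphenyl)-5-hydroxy-3,6,7-trimethoxy-4H-chromen-4-one F6.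
- Exhaustive benzylation (BnBr, K2CO3, DMF, 70 °C) gives 20.

Step 13. Hydride transfer to the crowded, donor-substituted tetrasubstituted double bond may not occur. The two faces may be poorly differentiated. C2 may also erode through ring opening while C3 is being equilibrated.
The fallback moves the enantioselection from the alkene to the ketone. It sets out from 20 and returns at 23.
- The small achiral hydride LiBH(s-Bu)3 in THF at −78 °C performs the 1,4-reduction known for chromones. After the quench, catalytic DBU gives the racemic trans ketone F7. Ring opening is harmless at this point.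
- A kinetic resolution by Noyori–Ikariya transfer hydrogenation follows, with RuCl(p-cymene)[(R,R)-TsDPEN] and HCO2H/Et3N at rt, as practised on racemic flavanones.
- This should consume the (2S,3S) enantiomer, in which the carbonyl face preferred by the catalyst is also the axial one, giving (2S,3R,4S)-5-(benzyloxy)-2-[2,5-bis(benzyloxy)-4-methoxyphenyl]-3,6,7-trimethoxychroman-4-ol F8.
- Unreacted 23 is then separated by chromatography.

Step 10. The glycolate ester enolate may self-condense. The tetrahedral intermediate may also lose methoxide in place of thiolate, which would carry a second sulfur onto the acetal carbon.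
The fallback builds the acetal carbon from carbon disulfide and then exchanges one sulfur for oxygen. It sets out from 15 and returns at 17.
- Compound 15 is treated with LiN(SiMe3)2 (2.2 equiv), CS2 and then MeI (2.2 equiv), the standard ketene dithioacetal synthesis, to give methyl 2-methoxy-3,3-bis(methylsulfanyl)prop-2-enoate F9.
- One equivalent of NaOMe in refluxing MeOH replaces one methylsulfanyl group by addition–elimination, giving 17.

Further compounds
F1 | step 11 | 2,5-bis(benzyloxy)-4-methoxybenzoic acid | COc1cc(OCc2ccccc2)c(C(=O)O)cc1OCc1ccccc1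
F2 | step 11 | 2,5-bis(benzyloxy)-4-methoxybenzoyl chloride | COc1cc(OCc2ccccc2)c(C(=O)Cl)cc1OCc1ccccc1
F3 | step 11 | 1-(6-hydroxy-2,3,4-trimethoxyphenyl)-2-methoxyethan-1-one | COCC(=O)c1c(O)cc(OC)c(OC)c1OC
F4 | step 11 | 1-[2,5-bis(benzyloxy)-4-methoxyphenyl]-3-(6-hydroxy-2,3,4-trimethoxyphenyl)-2-methoxypropane-1,3-dione (enolisable, no fixed configuration) | COc1cc(OCc2ccccc2)c(C(=O)C(OC)C(=O)c2c(O)cc(OC)c(OC)c2OC)cc1OCc1ccccc1
F5 | step 11 | 2-[2,5-bis(benzyloxy)-4-methoxyphenyl]-3,5,6,7-tetramethoxy-4H-chromen-4-one | COc1cc(OCc2ccccc2)c(-c2oc3cc(OC)c(OC)c(OC)c3c(=O)c2OC)cc1OCc1ccccc1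
F6 | step 11 | 2-(2,5-dihydroxy-4-methoxyphenyl)-5-hydroxy-3,6,7-trimethoxy-4H-chromen-4-one | COc1cc(O)c(-c2oc3cc(OC)c(OC)c(O)c3c(=O)c2OC)cc1O
F7 | step 13 | racemic trans ketone, 23 together with its (2S,3S) enantiomer | COc1cc(OCc2ccccc2)c([C@H]2Oc3cc(OC)c(OC)c(OCc4ccccc4)c3C(=O)[C@@H]2OC)cc1OCc1ccccc1.COc1cc(OCc2ccccc2)c([C@@H]2Oc3cc(OC)c(OC)c(OCc4ccccc4)c3C(=O)[C@H]2OC)cc1OCc1ccccc1
F8 | step 13 | (2S,3R,4S)-5-(benzyloxy)-2-[2,5-bis(benzyloxy)-4-methoxyphenyl]-3,6,7-trimethoxychroman-4-ol | COc1cc(OCc2ccccc2)c([C@@H]2Oc3cc(OC)c(OC)c(OCc4ccccc4)c3[C@H](O)[C@H]2OC)cc1OCc1ccccc1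
F9 | step 10 | methyl 2-methoxy-3,3-bis(methylsulfanyl)prop-2-enoate | COC(=O)C(OC)=C(SC)SC
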